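The 14-membered carbocycle (C1–C14) is cut between C2 and C3. The feature exploited is the C4 tertiary carbinol (C4–OH, C4–CH3) flanked by the C3 methylene: it is what remains when a carbanion opens a 2,2-disubstituted oxirane at its CH2 end. In one operation the key step forms C2–C3, closes the 14-membered ring and unveils C4–OH with the configuration fixed beforehand on an open chain. Its substrate is an open-chain C2 phenyl sulfone that already holds the carvone-derived C1 centre and C12–C13 oxirane, the E-C8=C9 alkene, a silylated C5 carbinol and the C3–C4 oxirane.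

Key step: step 18

Remark: atoms carry the cembrane numbering of the target throughout (ring C1–C14; C15 is the vinylic carbon on C1, C16 its oxygenated carbon, C17 its methylene; methyls on C4, C8, C12), and anions formed by deprotonation are treated as ionised forms of the numbered compounds.
Remark: the cyclisation substrate 22 and its product 23 were checked atom by atom against the target and needed no correction; C10 in 20 and C2 in 23 are transient stereocentres carried as epimer mixtures.

Step 1
Reactants: 1 (R)-carvone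
Product: 2 chloro enone (10-chlorocarvone)
Conditions: Ca(OCl)2, solid CO2, CH2Cl2/H2O, 0 °C
Reagents that add atoms: calcium hypochlorite, [Ca+2].[O-]Cl.[O-]Cl
Why: HOCl formed in the flask should chlorinate the electron-rich 1,1-disubstituted alkene in an ene-type allylic chlorination, the electron-poor enone alkene and the stereocentre staying untouched.

Step 2
Reactants: 2 chloro enone
Product: 4 hydroxy enone (10-hydroxycarvone), via allylic acetate 3 (not isolated)
Conditions: KOAc, Bu4NI (cat.), DMF, 60 °C; then MeOH, K2CO3 (cat.), 23 °C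
Reagents that add atoms: potassium acetate, [K+].CC([O-])=O
Why: SN2 displacement of the primary allylic chloride by acetate followed by base-catalysed transesterification should free the allylic alcohol without affecting the enone.

Step 3
Reactants: 4 hydroxy enone
Product: 5 silyl ether enone
Conditions: TBSCl, imidazole, CH2Cl2, 23 °C
Reagents that add atoms: tert-butyldimethylsilyl chloride, CC(C)(C)[Si](C)(C)Cl
Why: Silylation of the primary alcohol should give an ether that survives every basic, reductive and organometallic step up to the end game.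

Step 4
Reactants: 5 silyl ether enone
Product: 6 trans-epoxy ketone
Conditions: 30% H2O2, NaOH (cat.), MeOH, 0 °C
Reagents that add atoms: hydrogen peroxide, OO
Why: Weitz–Scheffer nucleophilic epoxidation should proceed by axial conjugate addition of hydroperoxide anti to the C1 side chain, so that substrate control sets C12 and C13 with the oxirane trans to the C15 substituent.

Step 5
Reactants: 6 trans-epoxy ketone
Product: 7 hydroxy epoxy ketone
Conditions: NaN(SiMe3)2, THF, −78 °C; 2-(phenylsulfonyl)-3-phenyloxaziridine, −78 °C; AcOH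
Reagents that add atoms: 2-(phenylsulfonyl)-3-phenyloxaziridine, O=S(=O)(c1ccccc1)N1OC1c1ccccc1
Why: Davis enolate hydroxylation should occur at C2, the only enolisable position, and the new carbinol centre needs no control because it is destroyed in step 6.

Step 6
Reactants: 7 hydroxy epoxy ketone
Product: 9 hydroxy ester, via aldehyde ester 8 (not isolated)
Conditions: Pb(OAc)4, MeOH/PhMe (1:1), 0 °C; then NaBH4, −40 °C, same flask
Reagents that add atoms: methanol, CO
Why: Criegee cleavage of the methanol hemiketal of the ketol should cut C11–C2 into the C11 methyl ester and the C2 aldehyde, which borohydride reduces at once (aldehyde before glycidic ester), so that C1 has no time to epimerise.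

Step 7
Reactants: 9 hydroxy ester
Product: 10 sulfide ester
Conditions: N-(phenylthio)succinimide, PBu3, PhMe, 23 °C
Reagents that add atoms: N-(phenylthio)succinimide, O=C1CCC(=O)N1Sc1ccccc1
Why: Hata-type thioetherification (alkoxyphosphonium displaced by thiophenolate at the primary C2) should install sulfur without free thiol and without touching C1 or the glycidic ester.

Step 8
Reactants: 10 sulfide ester
Product: 11 epoxy alcohol
Conditions: iBu2AlH, CH2Cl2, −78 °C; aq. KNaC4H4O6
Reagents that add atoms: none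
Why: Hydride reduction of the ester to the primary C11 alcohol should leave the oxirane, the sulfide and the silyl ether intact at low temperature.

Step 9
Reactants: 11 epoxy alcohol
Product: 12 epoxy triflate
Conditions: Tf2O, 2,6-lutidine, CH2Cl2, −78 °C; cold aqueous wash, used crude at once
Reagents that add atoms: trifluoromethanesulfonic anhydride, O=S(=O)(OS(=O)(=O)C(F)(F)F)C(F)(F)F
Why: O-sulfonylation should give a leaving group reactive enough for SN2 at the hindered oxiranylmethyl carbon C11 at −78 °C.

Step 10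
Reactants: 13 geranyl bromide
Product: 14 geranyl phenyl sulfone
Conditions: PhSO2Na, DMF, 23 °C
Reagents that add atoms: sodium benzenesulfinate, [Na+].[O-]S(=O)c1ccccc1
Why: S-alkylation of the sulfinate by SN2 at the primary allylic bromide should keep the E geometry of the future C8=C9 bond.

Step 11
Reactants: 14 geranyl phenyl sulfone
Product: 15 sulfonyl aldehyde
Conditions: O3 (1.0 equiv), CH2Cl2/MeOH, −78 °C; then Me2S, −78 to 23 °C
Reagents that add atoms: ozone, [O-][O+]=O
Why: Ozonolysis should be chemoselective for the electron-rich terminal alkene, since the C8=C9 alkene is deactivated by the allylic sulfonyl group.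

Step 12
Reactants: 15 sulfonyl aldehyde; 16 isopropenylmagnesium bromide
Product: 17 racemic isopropenyl carbinol
Conditions: CH2=C(CH3)MgBr, THF, −78 °C; aq. NH4Cl
Reagents that add atoms: none
Why: Grignard 1,2-addition to the aldehyde at −78 °C should outrun deprotonation next to the sulfone, and the C5 carbinol formed as a racemate is resolved in step 13.

Step 13
Reactants: 17 racemic isopropenyl carbinol
Product: 18 epoxy alcohol (4S,5R)
Conditions: Ti(OiPr)4 (cat.), (−)-diisopropyl (2S,3S)-tartrate (cat.), t-BuOOH (0.55 equiv), 4 Å molecular sieves, CH2Cl2, −20 °C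
Reagents that add atoms: tert-butyl hydroperoxide, CC(C)(C)OO
Why: Sharpless kinetic resolution should epoxidise only the (5R)-alcohol, on the alkene face dictated by the tartrate, to give the erythro product, so that the reagent sets C4 and selects C5 while the (5S)-alcohol is left behind and can be recycled.

Step 14
Reactants: 18 epoxy alcohol
Product: 19 silylated epoxy sulfone
Conditions: TBSCl, imidazole, DMAP (cat.), DMF, 40 °C
Reagents that add atoms: tert-butyldimethylsilyl chloride, CC(C)(C)[Si](C)(C)Cl
Why: Silylation under base (no silyl triflate, which would trigger oxirane rearrangement) should block the C5 hydroxyl and with it any later Payne rearrangement.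

Step 15
Reactants: 19 silylated epoxy sulfone; 12 epoxy triflate
Product: 20 coupled sulfone
Conditions: 19, n-BuLi, THF, −78 °C; then 12, THF, −78 °C
Reagents that add atoms: none
Why: Alkylation of the allylic α-sulfonyl carbanion at C10 by SN2 on the triflate carbon C11 should form C10–C11 before either oxirane can react at −78 °C, and the C10 centre formed without control is removed in step 16.

Step 16
Reactants: 20 coupled sulfone
Product: 21 sulfide diepoxide
Conditions: Na(Hg) (6% Na), Na2HPO4, MeOH/THF, −20 °C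
Reagents that add atoms: none
Why: Reductive desulfonylation by electron transfer should cleave the allylic C10–S bond and protonate the allyl anion at its less substituted end C10, keeping the E-C8=C9 alkene, while oxiranes, silyl ethers and the aryl sulfide are inert at this temperature.

Step 17
Reactants: 21 sulfide diepoxide
Product: 22 sulfone diepoxide (cyclisation substrate)
Conditions: (NH4)6Mo7O24·4H2O (cat.), 30% H2O2, EtOH, 0 to 23 °C
Reagents that add atoms: hydrogen peroxide, OO
Why: Molybdate-catalysed peroxide oxidation of sulfide to sulfone should be far faster at sulfur than at the isolated alkenes.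

Step 18
Reactants: 22 sulfone diepoxide
Product: 23 macrocyclic hydroxy sulfone
Conditions: LiN(iPr)2 (1.1 equiv), THF, 2 mmol/L, −78 °C; DMPU, −78 to −20 °C; AcOH
Reagents that add atoms: none
Why: LiN(iPr)2 deprotonates C2 next to the sulfonyl group, and the carbanion attacks the unsubstituted C3 end of the C3–C4 oxirane in SN2 fashion, forming C2–C3 and releasing the C4 alkoxide. The closest known reaction type is the opening of epoxides by α-sulfonyl and other sulfur-stabilised carbanions, which has been used intramolecularly to close cembranoid rings. The one ring closed is the 14-membered carbocycle C1–C14, in a 14-endo-tet mode with respect to the oxirane (both oxirane carbons end up in the ring). No lasting stereocentre is created: C4 keeps the configuration set in step 13 because its C–O bond is not broken, and C2 becomes a sulfone-bearing centre formed without control and erased in step 19. Three selectivities are needed: C3 over C4 (C4 is fully substituted), the C3–C4 oxirane over the C12–C13 oxirane (the latter is reachable only by a strained 4-exo closure at C13 or a 5-endo closure at quaternary C12, and low temperature with a lithium counter-ion and no Lewis acid should favour the strain-free large-ring transition state), and ring closure over oligomerisation (high dilution). The C5 silyl ether keeps an alkoxide away from the reacting oxirane, and a silyl shift to the new C4 alkoxide would be harmless because both oxygens are freed in step 20.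

Step 19
Reactants: 23 macrocyclic hydroxy sulfone
Product: 24 macrocyclic bis-silyl ether
Conditions: Mg, MeOH, 23 °C
Reagents that add atoms: none
Why: Reductive desulfonylation by electron transfer from magnesium should replace the C2 sulfonyl group by hydrogen, merging both C2 epimers, with no β-leaving group available for elimination.

Step 20
Reactants: 24 macrocyclic bis-silyl ether
Product: 25 epoxy triol
Conditions: HF·pyridine, pyridine, THF, 0 to 23 °C
Reagents that add atoms: none
Why: Buffered fluoride desilylation should free the C5 and C16 hydroxyls without generating alkoxides or strong acid that could open the C12–C13 oxirane.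

Step 21
Reactants: 25 epoxy triol
Product: 26 keto aldehyde
Conditions: Dess–Martin periodinane, NaHCO3, CH2Cl2, 0 to 23 °C
Reagents that add atoms: none
Why: Dess–Martin oxidation should convert the secondary C5 carbinol into the ketone and the allylic C16 alcohol into the enal in one operation, the tertiary C4 hydroxyl being inert and the C5 stereocentre disappearing.

Step 22
Reactants: 26 keto aldehyde
Product: 27 keto acid
Conditions: NaClO2, NaH2PO4, 2-methyl-2-butene, t-BuOH/H2O, 0 to 23 °C
Reagents that add atoms: sodium chlorite, [Na+].[O-]Cl=O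
Why: Pinnick oxidation should take the enal to the acrylic acid while the scavenger alkene removes HOCl before it can reach C8=C9.

Step 23
Reactants: 27 keto acid
Product: 28 target methyl ester
Conditions: Me3SiCHN2, PhMe/MeOH, 0 °C
Reagents that add atoms: trimethylsilyldiazomethane, C[Si](C)(C)C=[N+]=[N-]
Why: Esterification with the diazomethane surrogate should methylate only the carboxylic acid under neutral conditions that spare the ketol, the oxirane and the C1 centre.

Compound list
1 | (R)-carvone, (5R)-2-methyl-5-(prop-1-en-2-yl)cyclohex-2-en-1-one | CC1=CC[C@H](CC1=O)C(C)=C | starting material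
2 | (5R)-5-(3-chloroprop-1-en-2-yl)-2-methylcyclohex-2-en-1-one | CC1=CC[C@H](CC1=O)C(=C)CCl | intermediate
3 | (5R)-5-[3-(acetyloxy)prop-1-en-2-yl]-2-methylcyclohex-2-en-1-one | CC1=CC[C@H](CC1=O)C(=C)COC(C)=O | intermediate
4 | (5R)-5-(3-hydroxyprop-1-en-2-yl)-2-methylcyclohex-2-en-1-one | CC1=CC[C@H](CC1=O)C(=C)CO | intermediate
5 | (5R)-5-{3-[(tert-butyldimethylsilyl)oxy]prop-1-en-2-yl}-2-methylcyclohex-2-en-1-one | CC1=CC[C@H](CC1=O)C(=C)CO[Si](C)(C)C(C)(C)C | intermediate
6 | (1R,4R,6R)-4-{3-[(tert-butyldimethylsilyl)oxy]prop-1-en-2-yl}-1-methyl-7-oxabicyclo[4.1.0]heptan-2-one (oxirane trans to the side chain) | C=C(CO[Si](C)(C)C(C)(C)C)[C@H]1CC(=O)[C@]2(C)O[C@@H]2C1 | intermediate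
7 | 3-hydroxy derivative of 6 (hydroxyl on the CH next to the ketone, both epimers; other centres as in 6) | C=C(CO[Si](C)(C)C(C)(C)C)[C@H]1C(O)C(=O)[C@]2(C)O[C@@H]2C1 | intermediate
8 | methyl (2R,3R)-3-[(2S)-3-{[(tert-butyldimethylsilyl)oxy]methyl}-2-formylbut-3-en-1-yl]-2-methyloxirane-2-carboxylate | C=C(CO[Si](C)(C)C(C)(C)C)[C@@H](C=O)C[C@H]1O[C@@]1(C)C(=O)OC | intermediate
9 | methyl (2R,3R)-3-[(2S)-3-{[(tert-butyldimethylsilyl)oxy]methyl}-2-(hydroxymethyl)but-3-en-1-yl]-2-methyloxirane-2-carboxylate | C=C(CO[Si](C)(C)C(C)(C)C)[C@@H](CO)C[C@H]1O[C@@]1(C)C(=O)OC | intermediate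
10 | methyl (2R,3R)-3-[(2S)-3-{[(tert-butyldimethylsilyl)oxy]methyl}-2-[(phenylsulfanyl)methyl]but-3-en-1-yl]-2-methyloxirane-2-carboxylate | C=C(CO[Si](C)(C)C(C)(C)C)[C@@H](CSc1ccccc1)C[C@H]2O[C@@]2(C)C(=O)OC | intermediate
11 | {(2S,3R)-3-[(2S)-3-{[(tert-butyldimethylsilyl)oxy]methyl}-2-[(phenylsulfanyl)methyl]but-3-en-1-yl]-2-methyloxiran-2-yl}methanol | C=C(CO[Si](C)(C)C(C)(C)C)[C@@H](CSc1ccccc1)C[C@H]2O[C@@]2(C)CO | intermediate
12 | trifluoromethanesulfonate of 11 (C11–OTf) | C=C(CO[Si](C)(C)C(C)(C)C)[C@@H](CSc1ccccc1)C[C@H]2O[C@@]2(C)COS(=O)(=O)C(F)(F)F | intermediate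
13 | geranyl bromide, (2E)-1-bromo-3,7-dimethylocta-2,6-diene | CC(C)=CCC/C(C)=C/CBr | starting material
14 | geranyl phenyl sulfone, {[(2E)-3,7-dimethylocta-2,6-dien-1-yl]sulfonyl}benzene | CC(C)=CCC/C(C)=C/CS(=O)(=O)c1ccccc1 | intermediate
15 | (4E)-4-methyl-6-(phenylsulfonyl)hex-4-enal | O=CCC/C(C)=C/CS(=O)(=O)c1ccccc1 | intermediate
16 | isopropenylmagnesium bromide, CH2=C(CH3)MgBr (solution in THF) | C=C(C)[Mg]Br | starting material
17 | racemic (6E)-2,6-dimethyl-8-(phenylsulfonyl)octa-1,6-dien-3-ol | C=C(C)C(O)CC/C(C)=C/CS(=O)(=O)c1ccccc1 | intermediate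
18 | (1R,4E)-4-methyl-1-[(2S)-2-methyloxiran-2-yl]-6-(phenylsulfonyl)hex-4-en-1-ol | O=S(=O)(c1ccccc1)C/C=C(C)/CC[C@@H](O)[C@]2(C)CO2 | intermediate
19 | tert-butyldimethylsilyl ether of 18 | O=S(=O)(c1ccccc1)C/C=C(C)/CC[C@@H](O[Si](C)(C)C(C)(C)C)[C@]2(C)CO2 | intermediate
20 | open chain PhS–C2H2–C1H[C15(=C17H2)C16H2OTBS]–C14H2–(C13–C12 oxirane, 12-CH3)–C11H2–C10H(SO2Ph)–C9H=C8(CH3)–C7H2–C6H2–C5H(OTBS)–(C4–C3 oxirane, 4-CH3); 1S,4S,5R,12S,13R,8E; C10 epimers | c1ccccc1SC[C@H](C(=C)CO[Si](C)(C)C(C)(C)C)C[C@H]2O[C@@]2(C)CC(S(=O)(=O)c3ccccc3)/C=C(C)/CC[C@@H](O[Si](C)(C)C(C)(C)C)[C@]4(C)CO4 | intermediate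
21 | as 20 with C10H2 in place of C10H(SO2Ph); 1S,4S,5R,12S,13R,8E | c1ccccc1SC[C@H](C(=C)CO[Si](C)(C)C(C)(C)C)C[C@H]2O[C@@]2(C)CC/C=C(C)/CC[C@@H](O[Si](C)(C)C(C)(C)C)[C@]3(C)CO3 | intermediate
22 | as 21 with PhSO2 in place of PhS at C2 (cyclisation substrate); 1S,4S,5R,12S,13R,8E | O=S(=O)(c1ccccc1)C[C@H](C(=C)CO[Si](C)(C)C(C)(C)C)C[C@H]2O[C@@]2(C)CC/C=C(C)/CC[C@@H](O[Si](C)(C)C(C)(C)C)[C@]3(C)CO3 | intermediate
23 | (1S,4S,5R,8E,12S,13R)-5,16-bis[(tert-butyldimethylsilyl)oxy]-12,13-epoxy-2-(phenylsulfonyl)cembra-8,15(17)-dien-4-ol, C2 epimers | C=C(CO[Si](C)(C)C(C)(C)C)[C@H]1C(S(=O)(=O)c2ccccc2)C[C@](C)(O)[C@H](O[Si](C)(C)C(C)(C)C)CC/C(C)=C/CC[C@]3(C)O[C@@H]3C1 | intermediate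
24 | (1S,4S,5R,8E,12S,13R)-5,16-bis[(tert-butyldimethylsilyl)oxy]-12,13-epoxycembra-8,15(17)-dien-4-ol | C=C(CO[Si](C)(C)C(C)(C)C)[C@H]1CC[C@](C)(O)[C@H](O[Si](C)(C)C(C)(C)C)CC/C(C)=C/CC[C@]2(C)O[C@@H]2C1 | intermediate
25 | (1S,4S,5R,8E,12S,13R)-12,13-epoxycembra-8,15(17)-diene-4,5,16-triol | C=C(CO)[C@H]1CC[C@](C)(O)[C@H](O)CC/C(C)=C/CC[C@]2(C)O[C@@H]2C1 | intermediate
26 | (1S,4S,8E,12S,13R)-12,13-epoxy-4-hydroxy-5-oxocembra-8,15(17)-dien-16-al | C=C(C=O)[C@H]1CC[C@](C)(O)C(=O)CC/C(C)=C/CC[C@]2(C)O[C@@H]2C1 | intermediate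
27 | (1S,4S,8E,12S,13R)-12,13-epoxy-4-hydroxy-5-oxocembra-8,15(17)-dien-16-oic acid | C=C(C(=O)O)[C@H]1CC[C@](C)(O)C(=O)CC/C(C)=C/CC[C@]2(C)O[C@@H]2C1 | intermediate
28 | methyl (1S,4S,8E,12S,13R)-12,13-epoxy-4-hydroxy-5-oxocembra-8,15(17)-dien-16-oate (CNP0154954.4) | C=C(C(=O)OC)[C@H]1CC[C@](C)(O)C(=O)CC/C(C)=C/CC[C@]2(C)O[C@@H]2C1 | target

Total step count: 23 (steps 1–9 from carvone, steps 10–14 from geranyl bromide, steps 15–23 after the union).
Longest linear sequence: 18 steps (steps 1–9, then 15–23).

Steps most likely to fail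

Step 18. The C2 carbanion may be used up by 4-exo attack on the nearer C12–C13 oxirane (cyclobutane formation) or by intermolecular opening, or attack at the hindered C3 methylene may be too slow. The fallback reverses donor and acceptor across the same C2–C3 bond, so that no carbanion is formed near the C12–C13 oxirane; it sets out from 9 and comes back at 24. The C2 hydroxyl of 9 is silylated (Et3SiCl, imidazole) to the triethylsilyl ether ester F1, which iBu2AlH reduces to the epoxy alcohol F2; Tf2O/2,6-lutidine gives the triflate F3, and alkylation of lithiated 19 as in step 15 gives the coupled C10 sulfone F4, from which Na(Hg) as in step 16 gives the diepoxide F5. PhSNa in THF opens only the terminal oxirane, at C3 and without touching the C4–O bond, to the hydroxy sulfide F6, and molybdate/H2O2 oxidation gives the hydroxy sulfone F7. Pyridinium p-toluenesulfonate in MeOH removes the primary triethylsilyl group to give the diol sulfone F8, and TsCl/pyridine sulfonylates only the primary C2 hydroxyl to give the tosylate F9. LiN(iPr)2 (2.2 equiv, THF, high dilution) forms the C4 alkoxide and the C3 sulfonyl carbanion, which displaces the C2 tosylate to close the ring as the macrocyclic C3 sulfone F10; Na(Hg)/Na2HPO4 then removes the sulfonyl group and gives 24.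

Step 6. The β,γ-unsaturated aldehyde may enolise before it is reduced (loss of the C1 configuration or migration of the C15=C17 bond into conjugation), or the hindered ketol may cleave slowly. The fallback changes the cleavage manifold; it sets out from 7 and comes back at 11. NaBH4 (MeOH, 0 °C) reduces the ketone to the ring diol F11; NaIO4 in THF/pH 7 buffer cleaves it to the dialdehyde F12, which is not isolated but reduced in the same flask by NaBH4 to the open-chain diol F13. N-(phenylthio)succinimide/PBu3 (one equivalent, 0 °C) should then react at the less hindered C2 carbinol, the C11 carbinol being flanked by the fully substituted oxirane carbon, and give 11.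

Step 17. The peroxide oxidation may also epoxidise C8=C9 or open the terminal oxirane by solvolysis. The fallback moves the sulfur oxidation ahead of the fragment union; it sets out from 11 and comes back at 22. Molybdate/H2O2 oxidises 11, which has neither the trisubstituted alkene nor the terminal oxirane, to the sulfone alcohol F14; Tf2O/2,6-lutidine gives the sulfone triflate F15, and alkylation of lithiated 19 as in step 15 (the allylic carbanion is too weak a base to deprotonate the alkyl sulfone) gives the bis-sulfone F16. Na(Hg)/Na2HPO4 at −40 °C should cleave only the allylic C10–S bond, the unactivated primary sulfone needing a higher temperature, and give 22.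

Further compounds
F1 | step 18 | triethylsilyl ether ester (9 with C2–OSiEt3) | C=C(CO[Si](C)(C)C(C)(C)C)[C@@H](CO[Si](CC)(CC)CC)C[C@H]1O[C@@]1(C)C(=O)OC
F2 | step 18 | epoxy alcohol (F1 with C11H2OH in place of the ester) | C=C(CO[Si](C)(C)C(C)(C)C)[C@@H](CO[Si](CC)(CC)CC)C[C@H]1O[C@@]1(C)CO
F3 | step 18 | triflate of F2 | C=C(CO[Si](C)(C)C(C)(C)C)[C@@H](CO[Si](CC)(CC)CC)C[C@H]1O[C@@]1(C)COS(=O)(=O)C(F)(F)F
F4 | step 18 | coupled C10 sulfone (20 with C2–OSiEt3 in place of C2–SPh; C10 epimers) | CC[Si](CC)(CC)OC[C@H](C(=C)CO[Si](C)(C)C(C)(C)C)C[C@H]1O[C@@]1(C)CC(S(=O)(=O)c2ccccc2)/C=C(C)/CC[C@@H](O[Si](C)(C)C(C)(C)C)[C@]3(C)CO3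
F5 | step 18 | diepoxide (21 with C2–OSiEt3 in place of C2–SPh) | CC[Si](CC)(CC)OC[C@H](C(=C)CO[Si](C)(C)C(C)(C)C)C[C@H]1O[C@@]1(C)CC/C=C(C)/CC[C@@H](O[Si](C)(C)C(C)(C)C)[C@]2(C)CO2
F6 | step 18 | hydroxy sulfide (C3–SPh, C4–OH, 4R) | CC[Si](CC)(CC)OC[C@H](C(=C)CO[Si](C)(C)C(C)(C)C)C[C@H]1O[C@@]1(C)CC/C=C(C)/CC[C@@H](O[Si](C)(C)C(C)(C)C)[C@@](C)(O)CSc2ccccc2
F7 | step 18 | hydroxy sulfone (C3–SO2Ph, C4–OH) | CC[Si](CC)(CC)OC[C@H](C(=C)CO[Si](C)(C)C(C)(C)C)C[C@H]1O[C@@]1(C)CC/C=C(C)/CC[C@@H](O[Si](C)(C)C(C)(C)C)[C@@](C)(O)CS(=O)(=O)c2ccccc2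
F8 | step 18 | diol sulfone (C2–OH free) | OC[C@H](C(=C)CO[Si](C)(C)C(C)(C)C)C[C@H]1O[C@@]1(C)CC/C=C(C)/CC[C@@H](O[Si](C)(C)C(C)(C)C)[C@@](C)(O)CS(=O)(=O)c2ccccc2
F9 | step 18 | C2 tosylate of F8 | Cc1ccc(cc1)S(=O)(=O)OC[C@H](C(=C)CO[Si](C)(C)C(C)(C)C)C[C@H]2O[C@@]2(C)CC/C=C(C)/CC[C@@H](O[Si](C)(C)C(C)(C)C)[C@@](C)(O)CS(=O)(=O)c3ccccc3
F10 | step 18 | macrocyclic C3 sulfone (24 with SO2Ph on C3; C3 epimers) | C=C(CO[Si](C)(C)C(C)(C)C)[C@H]1CC(S(=O)(=O)c2ccccc2)[C@](C)(O)[C@H](O[Si](C)(C)C(C)(C)C)CC/C(C)=C/CC[C@]3(C)O[C@@H]3C1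
F11 | step 6 | ring diol (7 with the ketone reduced; carbinol epimers) | C=C(CO[Si](C)(C)C(C)(C)C)[C@H]1C(O)C(O)[C@]2(C)O[C@@H]2C1
F12 | step 6 | dialdehyde (C2 and C11 aldehydes) | C=C(CO[Si](C)(C)C(C)(C)C)[C@@H](C=O)C[C@H]1O[C@@]1(C)C=O
F13 | step 6 | open-chain diol (C2–OH and C11–OH) | C=C(CO[Si](C)(C)C(C)(C)C)[C@@H](CO)C[C@H]1O[C@@]1(C)CO
F14 | step 17 | sulfone alcohol (11 with SO2Ph in place of SPh) | C=C(CO[Si](C)(C)C(C)(C)C)[C@@H](CS(=O)(=O)c1ccccc1)C[C@H]2O[C@@]2(C)CO
F15 | step 17 | sulfone triflate (triflate of F14) | C=C(CO[Si](C)(C)C(C)(C)C)[C@@H](CS(=O)(=O)c1ccccc1)C[C@H]2O[C@@]2(C)COS(=O)(=O)C(F)(F)F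
F16 | step 17 | bis-sulfone (22 with SO2Ph also on C10; C10 epimers) | O=S(=O)(c1ccccc1)C[C@H](C(=C)CO[Si](C)(C)C(C)(C)C)C[C@H]2O[C@@]2(C)CC(S(=O)(=O)c3ccccc3)/C=C(C)/CC[C@@H](O[Si](C)(C)C(C)(C)C)[C@]4(C)CO4
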